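## Retrosynthetic overview

- The (E)-enal comes from a Wittig two-carbon homologation of the benzodioxane-7-carbaldehyde, which comes from the 7-carbonitrile (the nitrile is carried as an aldehyde surrogate that survives radical conditions).
- The dioxane ring is the only ring formed (both benzene rings are bought). It is closed last at the benzylic C2–O1 bond by a new intramolecular dehydrogenative benzylic C–H aryloxylation, which sets C2 trans to C3.
- The phenol oxygen comes from an aryl bromide (Miyaura borylation, then oxidation). The C3–O4 aryl ether comes from Mitsunobu inversion of (R)-1-(3,4,5-trimethoxyphenyl)propan-2-ol with 3-bromo-4-hydroxy-5-methoxybenzonitrile.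
- The alcohol comes from 3,4,5-trimethoxyphenylmagnesium bromide and (R)-propylene oxide, the single source of absolute configuration.

Assumption: the bromotrimethoxybenzene, (R)-propylene oxide, the bromohydroxymethoxybenzonitrile and (triphenylphosphoranylidene)acetaldehyde are bought. Ring A is the trimethoxyphenyl ring and ring B is the benzonitrile ring. The target is the trans-(2S,3S) isomer.

## Route

Step 1
Reactants: 1 5-bromo-1,2,3-trimethoxybenzene; 2 (R)-propylene oxide [(2R)-2-methyloxirane]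
Product: 4 (2R)-1-(3,4,5-trimethoxyphenyl)propan-2-ol, via aryl Grignard reagent 3 (not isolated)
Conditions: Mg, THF, 50 °C; then CuBr·SMe2 (10 mol %), 2, −30 → 0 °C; aq. NH4Cl
Reagents that add atoms: none
Why: Copper-catalysed Grignard opening of a terminal epoxide (SN2 at the unsubstituted CH2), so the carbinol stereocentre of 2 is never touched and stays (R).

Step 2
Reactants: 4 (2R)-1-(3,4,5-trimethoxyphenyl)propan-2-ol; 5 3-bromo-4-hydroxy-5-methoxybenzonitrile
Product: 6 3-bromo-5-methoxy-4-{[(2S)-1-(3,4,5-trimethoxyphenyl)propan-2-yl]oxy}benzonitrile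
Conditions: PPh3 (1.5 equiv), DIAD (1.5 equiv), THF, 0 °C → rt
Reagents that add atoms: none
Why: Mitsunobu reaction, a redox condensation in which the acidic cyanophenol substitutes the secondary carbinol carbon by SN2 with inversion, (R) to (S); this carbon becomes C3 of the target.

Step 3
Reactants: 6 3-bromo-5-methoxy-4-{[(2S)-1-(3,4,5-trimethoxyphenyl)propan-2-yl]oxy}benzonitrile
Product: 7 3-methoxy-5-(4,4,5,5-tetramethyl-1,3,2-dioxaborolan-2-yl)-4-{[(2S)-1-(3,4,5-trimethoxyphenyl)propan-2-yl]oxy}benzonitrile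
Conditions: B2pin2 (1.3 equiv), Pd(dppf)Cl2 (5 mol %), KOAc (3 equiv), 1,4-dioxane, 90 °C
Reagents that add atoms: bis(pinacolato)diboron, CC1(C)OB(OC1(C)C)B1OC(C)(C)C(C)(C)O1
Why: Miyaura borylation; the aryl bromide is the only site for oxidative addition, and the nitrile, ethers and stereocentre are inert.

Step 4
Reactants: 7 3-methoxy-5-(4,4,5,5-tetramethyl-1,3,2-dioxaborolan-2-yl)-4-{[(2S)-1-(3,4,5-trimethoxyphenyl)propan-2-yl]oxy}benzonitrile
Product: 8 3-hydroxy-5-methoxy-4-{[(2S)-1-(3,4,5-trimethoxyphenyl)propan-2-yl]oxy}benzonitrile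
Conditions: potassium peroxymonosulfate triple salt (2KHSO5·KHSO4·K2SO4; 1.1 equiv KHSO5), acetone/H2O 1:1, 0 °C, 15 min
Reagents that add atoms: potassium peroxymonosulfate, [K+].OOS(=O)(=O)[O-]
Why: Oxidation of the arylboronate (1,2-shift of the aryl group from boron to oxygen) puts the OH exactly where the bromine was, ortho to the ether oxygen; the short cold exposure spares the nitrile and ring A.

Step 5
Reactants: 8 3-hydroxy-5-methoxy-4-{[(2S)-1-(3,4,5-trimethoxyphenyl)propan-2-yl]oxy}benzonitrile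
Product: 11 (2S,3S)-5-methoxy-3-methyl-2-(3,4,5-trimethoxyphenyl)-2,3-dihydro-1,4-benzodioxine-7-carbonitrile, via benzylic radical 9 (not isolated), via benzylic cation 10 (not isolated)
Conditions: CuCl (10 mol %), 2,2′-bis(2-oxazoline) (12 mol %), N-fluorobenzenesulfonimide (NFSI, 1.3 equiv, added over 4 h), CH2Cl2/HFIP 4:1, 0.02 M, 30 °C
Reagents that add atoms: none
Why: Proposed new method: an intramolecular dehydrogenative benzylic C–H aryloxylation by copper radical relay, in which monovalent copper reduces NFSI to the sulfonimidyl radical, this abstracts a hydrogen atom from the only secondary benzylic CH2 (activated by ring A; the tertiary C–H next to oxygen, the OMe groups and the cyano-deactivated ring B react more slowly) to give radical 9, divalent copper oxidises 9 to the 3,4,5-trimethoxybenzyl cation 10 (radical–polar crossover), and the ortho phenol oxygen closes the 6-membered ring so that the aryl group sits equatorial and trans to the methyl group on the existing (S) carbon, which fixes C2 as (S), while the acidic co-product (PhSO2)2NH lets any cis isomer re-ionise at the benzylic C–O bond and settle as the more stable trans isomer; the closest known reaction type is the copper/NFSI radical-relay (Kharasch–Sosnovsky-type) benzylic C–H etherification with alcohols, which has not been shown with a phenol, in a ring-forming mode or for 1,4-benzodioxanes.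

Step 6
Reactants: 11 (2S,3S)-5-methoxy-3-methyl-2-(3,4,5-trimethoxyphenyl)-2,3-dihydro-1,4-benzodioxine-7-carbonitrile
Product: 13 (2S,3S)-5-methoxy-3-methyl-2-(3,4,5-trimethoxyphenyl)-2,3-dihydro-1,4-benzodioxine-7-carbaldehyde, via aluminium aldimine 12 (not isolated)
Conditions: iBu2AlH (1.3 equiv), CH2Cl2, −78 → −40 °C; then 1 M aq. HCl, 0 °C
Reagents that add atoms: water, O
Why: Partial hydride reduction of the aryl nitrile stops at the N-aluminated aldimine, which is hydrolysed to the aldehyde on work-up; the aryl ethers and both stereocentres are untouched.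

Step 7
Reactants: 13 (2S,3S)-5-methoxy-3-methyl-2-(3,4,5-trimethoxyphenyl)-2,3-dihydro-1,4-benzodioxine-7-carbaldehyde; 14 (triphenylphosphoranylidene)acetaldehyde
Product: 15 (2E)-3-[(2S,3S)-5-methoxy-3-methyl-2-(3,4,5-trimethoxyphenyl)-2,3-dihydro-1,4-benzodioxin-7-yl]prop-2-enal (target)
Conditions: 14 (1.3 equiv), toluene, 90 °C
Reagents that add atoms: none
Why: Wittig reaction with a stabilised formyl ylide gives the (E)-enal selectively; neutral conditions leave the benzodioxane stereocentres alone.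

## Compound list

1 | 5-bromo-1,2,3-trimethoxybenzene | COc1cc(Br)cc(OC)c1OC | starting material
2 | (R)-propylene oxide, (2R)-2-methyloxirane | C[C@@H]1CO1 | starting material
3 | (3,4,5-trimethoxyphenyl)magnesium bromide (not isolated) | COc1cc([Mg]Br)cc(OC)c1OC | intermediate
4 | (2R)-1-(3,4,5-trimethoxyphenyl)propan-2-ol | C[C@@H](O)Cc1cc(OC)c(OC)c(OC)c1 | intermediate
5 | 3-bromo-4-hydroxy-5-methoxybenzonitrile | COc1cc(C#N)cc(Br)c1O | starting material
6 | 3-bromo-5-methoxy-4-{[(2S)-1-(3,4,5-trimethoxyphenyl)propan-2-yl]oxy}benzonitrile | C[C@@H](Cc1cc(OC)c(OC)c(OC)c1)Oc1c(Br)cc(C#N)cc1OC | intermediate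
7 | 3-methoxy-5-(4,4,5,5-tetramethyl-1,3,2-dioxaborolan-2-yl)-4-{[(2S)-1-(3,4,5-trimethoxyphenyl)propan-2-yl]oxy}benzonitrile | C[C@@H](Cc1cc(OC)c(OC)c(OC)c1)Oc1c(B2OC(C)(C)C(C)(C)O2)cc(C#N)cc1OC | intermediate
8 | 3-hydroxy-5-methoxy-4-{[(2S)-1-(3,4,5-trimethoxyphenyl)propan-2-yl]oxy}benzonitrile | C[C@@H](Cc1cc(OC)c(OC)c(OC)c1)Oc1c(O)cc(C#N)cc1OC | intermediate
9 | (2S)-2-(4-cyano-2-hydroxy-6-methoxyphenoxy)-1-(3,4,5-trimethoxyphenyl)propyl radical, the benzylic radical of 8 (not isolated) | C[C@@H]([CH]c1cc(OC)c(OC)c(OC)c1)Oc1c(O)cc(C#N)cc1OC | intermediate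
10 | (2S)-2-(4-cyano-2-hydroxy-6-methoxyphenoxy)-1-(3,4,5-trimethoxyphenyl)propyl cation, the benzylic cation of 8 (not isolated) | C[C@@H]([CH+]c1cc(OC)c(OC)c(OC)c1)Oc1c(O)cc(C#N)cc1OC | intermediate
11 | (2S,3S)-5-methoxy-3-methyl-2-(3,4,5-trimethoxyphenyl)-2,3-dihydro-1,4-benzodioxine-7-carbonitrile | COc1cc([C@@H]2Oc3cc(C#N)cc(OC)c3O[C@H]2C)cc(OC)c1OC | intermediate
12 | N-(diisobutylaluminio) aldimine of 13, the reduced nitrile before hydrolysis (not isolated) | COc1cc([C@@H]2Oc3cc(C=N[Al](CC(C)C)CC(C)C)cc(OC)c3O[C@H]2C)cc(OC)c1OC | intermediate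
13 | (2S,3S)-5-methoxy-3-methyl-2-(3,4,5-trimethoxyphenyl)-2,3-dihydro-1,4-benzodioxine-7-carbaldehyde | COc1cc([C@@H]2Oc3cc(C=O)cc(OC)c3O[C@H]2C)cc(OC)c1OC | intermediate
14 | (triphenylphosphoranylidene)acetaldehyde | O=CC=P(c1ccccc1)(c1ccccc1)c1ccccc1 | starting material
15 | (2E)-3-[(2S,3S)-5-methoxy-3-methyl-2-(3,4,5-trimethoxyphenyl)-2,3-dihydro-1,4-benzodioxin-7-yl]prop-2-enal | COc1cc([C@@H]2Oc3cc(/C=C/C=O)cc(OC)c3O[C@H]2C)cc(OC)c1OC | target

## Step count and risk

Total steps: 7. Longest linear sequence: 7 steps (1 to 15).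

**Step 5 (proposed new step, highest risk).** Several things could go wrong:
- The sulfonimidyl radical may take the phenol O–H instead of the benzylic C–H, stalling the copper cycle or giving phenol coupling products.
- It may add to ring A.
- The product's own benzylic C2–H may be oxidised further.
- Ring closure may give a poor trans:cis ratio if equilibration is slow.

Fallback (known chemistry; sets out from 5 and Grignard reagent 3, comes back at 11). The benzylic carbon is oxygenated from the start and the ring is closed by the classical acid-mediated cyclisation of a benzylic alcohol onto an ortho phenol. Mitsunobu etherification of 5 with (2R)-2-hydroxy-N-methoxy-N-methylpropanamide (PPh3, DIAD, THF; inversion) gives (2S)-2-(2-bromo-4-cyano-6-methoxyphenoxy)-N-methoxy-N-methylpropanamide F4. Grignard reagent 3 (THF, −40 → 0 °C; aq. NH4Cl) gives 3-bromo-5-methoxy-4-{[(2S)-1-oxo-1-(3,4,5-trimethoxyphenyl)propan-2-yl]oxy}benzonitrile F5, which is reduced at once with NaBH4/CeCl3·7H2O (MeOH, −40 °C) to 3-bromo-4-{[(2S)-1-hydroxy-1-(3,4,5-trimethoxyphenyl)propan-2-yl]oxy}-5-methoxybenzonitrile F6 as a mixture of carbinol epimers, both of which are used. Borylation as in step 3 gives 4-{[(2S)-1-hydroxy-1-(3,4,5-trimethoxyphenyl)propan-2-yl]oxy}-3-methoxy-5-(4,4,5,5-tetramethyl-1,3,2-dioxaborolan-2-yl)benzonitrile F7, and oxidation as in step 4 gives 3-hydroxy-4-{[(2S)-1-hydroxy-1-(3,4,5-trimethoxyphenyl)propan-2-yl]oxy}-5-methoxybenzonitrile F8. BF3·OEt2 (0.3 equiv, CH2Cl2, 0 °C) ionises the benzylic alcohol of either epimer to the same trimethoxybenzyl cation, which the phenol captures under thermodynamic control to give trans 11.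

**Step 2 (Mitsunobu at a secondary carbon with a di-ortho-substituted phenol).** Elimination to (E)-isoelemicin or aryl-assisted ionisation could lower yield or ee.

Fallback (sets out from 5 and Grignard reagent 3, comes back at 6). The aryl–CH2 bond is made last, so no substitution is needed at the hindered carbinol carbon. Mitsunobu etherification of 5 with methyl (R)-lactate (PPh3, DIAD, THF; inversion at an activated, unhindered carbinol) gives methyl (2S)-2-(2-bromo-4-cyano-6-methoxyphenoxy)propanoate F1. LiBH4 (THF, 0 °C) reduces only the ester to 3-bromo-4-{[(2S)-1-hydroxypropan-2-yl]oxy}-5-methoxybenzonitrile F2. TsCl, Et3N and DMAP (CH2Cl2) give (2S)-2-(2-bromo-4-cyano-6-methoxyphenoxy)propyl 4-methylbenzenesulfonate F3. Copper-catalysed coupling of F3 with Grignard reagent 3 (Li2CuCl4 5 mol %, THF, −30 → 0 °C) gives 6; the stereocentre is not touched after the lactate Mitsunobu.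

**Step 7 (Wittig with the formyl ylide).** The electron-rich aldehyde may react sluggishly, and the product enal can react again to give a dienal.

Fallback (sets out from 13, comes back at 15). Horner–Wadsworth–Emmons reaction of 13 with triethyl phosphonoacetate (NaH, THF, 0 °C) gives ethyl (2E)-3-[(2S,3S)-5-methoxy-3-methyl-2-(3,4,5-trimethoxyphenyl)-2,3-dihydro-1,4-benzodioxin-7-yl]prop-2-enoate F9. iBu2AlH (2.2 equiv, CH2Cl2, −78 °C) gives (2E)-3-[(2S,3S)-5-methoxy-3-methyl-2-(3,4,5-trimethoxyphenyl)-2,3-dihydro-1,4-benzodioxin-7-yl]prop-2-en-1-ol F10. MnO2 (CH2Cl2, rt) oxidises the allylic alcohol to 15.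

## Further compounds

F1 | step 2 | methyl (2S)-2-(2-bromo-4-cyano-6-methoxyphenoxy)propanoate | C[C@@H](C(=O)OC)Oc1c(Br)cc(C#N)cc1OC
F2 | step 2 | 3-bromo-4-{[(2S)-1-hydroxypropan-2-yl]oxy}-5-methoxybenzonitrile | C[C@@H](CO)Oc1c(Br)cc(C#N)cc1OC
F3 | step 2 | (2S)-2-(2-bromo-4-cyano-6-methoxyphenoxy)propyl 4-methylbenzenesulfonate | C[C@@H](COS(=O)(=O)c1ccc(C)cc1)Oc1c(Br)cc(C#N)cc1OC
F4 | step 5 | (2S)-2-(2-bromo-4-cyano-6-methoxyphenoxy)-N-methoxy-N-methylpropanamide | C[C@@H](C(=O)N(C)OC)Oc1c(Br)cc(C#N)cc1OC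
F5 | step 5 | 3-bromo-5-methoxy-4-{[(2S)-1-oxo-1-(3,4,5-trimethoxyphenyl)propan-2-yl]oxy}benzonitrile | C[C@@H](C(=O)c1cc(OC)c(OC)c(OC)c1)Oc1c(Br)cc(C#N)cc1OC
F6 | step 5 | 3-bromo-4-{[(2S)-1-hydroxy-1-(3,4,5-trimethoxyphenyl)propan-2-yl]oxy}-5-methoxybenzonitrile (both carbinol epimers) | C[C@@H](C(O)c1cc(OC)c(OC)c(OC)c1)Oc1c(Br)cc(C#N)cc1OC
F7 | step 5 | 4-{[(2S)-1-hydroxy-1-(3,4,5-trimethoxyphenyl)propan-2-yl]oxy}-3-methoxy-5-(4,4,5,5-tetramethyl-1,3,2-dioxaborolan-2-yl)benzonitrile (both carbinol epimers) | C[C@@H](C(O)c1cc(OC)c(OC)c(OC)c1)Oc1c(B2OC(C)(C)C(C)(C)O2)cc(C#N)cc1OC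
F8 | step 5 | 3-hydroxy-4-{[(2S)-1-hydroxy-1-(3,4,5-trimethoxyphenyl)propan-2-yl]oxy}-5-methoxybenzonitrile (both carbinol epimers) | C[C@@H](C(O)c1cc(OC)c(OC)c(OC)c1)Oc1c(O)cc(C#N)cc1OC
F9 | step 7 | ethyl (2E)-3-[(2S,3S)-5-methoxy-3-methyl-2-(3,4,5-trimethoxyphenyl)-2,3-dihydro-1,4-benzodioxin-7-yl]prop-2-enoate | COc1cc([C@@H]2Oc3cc(/C=C/C(=O)OCC)cc(OC)c3O[C@H]2C)cc(OC)c1OC
F10 | step 7 | (2E)-3-[(2S,3S)-5-methoxy-3-methyl-2-(3,4,5-trimethoxyphenyl)-2,3-dihydro-1,4-benzodioxin-7-yl]prop-2-en-1-ol | COc1cc([C@@H]2Oc3cc(/C=C/CO)cc(OC)c3O[C@H]2C)cc(OC)c1OC
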